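**Retrosynthetic overview**
- Target ⇐ late C8 angeloylation, C9 ketone unmasking, C5 isobutyrylation and cis-dihydroxylation of a (Z)-C4=C5 cyclodecene-fused α-methylene lactone.
- Bicyclic core ⇐ one Ni/Cr operation on an acyclic (Z)-alkenyl iodide/aldehyde/γ-ester: the C5–C6 bond closes the ten-membered ring and the new C6 alkoxide closes the γ-lactone in the same flask.
- Acyclic precursor ⇐ auxiliary-controlled syn-aldol (C7–C8) between a succinyl thiazolidinethione and an α-aminoxy aldehyde.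
- That aldehyde ⇐ (R)-citronellal (C10 from the chiral pool) by ozonolysis, Normant carbocupration of propyne (Z-alkenyl iodide) and α-oxyamination.
- Ring order: carbocycle and lactone are formed together in step 11; there is no other ring-forming step.

Assumption: atom labels C1–C15 follow germacrane numbering of the target (C4 OH/Me, C5 isobutyrate, C6 lactone O, C8 angelate, C9 ketone, C10 Me), and the amine catalyst of step 6 is the enantiomer that oxidises the Si face of the enamine (the C9 centre it sets is erased in step 15).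

**Step 1**
Reactants: 1 (R)-citronellal
Product: 2 (6R)-8,8-dimethoxy-2,6-dimethyloct-2-ene
Conditions: HC(OMe)3, MeOH, PPTS (2 mol%), 0 °C → rt
Reagents that add atoms: trimethyl orthoformate COC(OC)OC; methanol CO
Why: Acid-catalysed acetalisation masks the aldehyde for the ozonolysis and Grignard steps; the mild orthoformate conditions avoid the carbonyl-ene cyclisation of citronellal and leave the chiral-pool C10 centre (R) untouched.

**Step 2**
Reactants: 2 (6R)-8,8-dimethoxy-2,6-dimethyloct-2-ene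
Product: 3 (4R)-6,6-dimethoxy-4-methylhexan-1-ol
Conditions: O3, CH2Cl2/MeOH, NaHCO3, −78 °C; then NaBH4, −78 → 0 °C
Reagents that add atoms: ozone [O-][O+]=O
Why: Ozonolysis of the only alkene with reductive borohydride work-up removes the isopropylidene carbons and leaves the primary alcohol at C3; the acetal and C10 are unaffected.

**Step 3**
Reactants: 3 (4R)-6,6-dimethoxy-4-methylhexan-1-ol
Product: 4 (3R)-6-bromo-1,1-dimethoxy-3-methylhexane
Conditions: CBr4, PPh3, 2,6-lutidine, CH2Cl2, 0 °C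
Reagents that add atoms: carbon tetrabromide BrC(Br)(Br)Br
Why: Appel bromination of the primary alcohol (SN2 at CH2), buffered so that the acetal survives.

**Step 4**
Reactants: 4 (3R)-6-bromo-1,1-dimethoxy-3-methylhexane; 5 propyne
Product: 8 (1Z,6R)-1-iodo-8,8-dimethoxy-2,6-dimethyloct-1-ene, via Grignard reagent 6 (not isolated), via alkenylcopper 7 (not isolated)
Conditions: Mg, THF; CuBr·SMe2, Et2O/Me2S, −45 °C; propyne, −25 °C; I2, THF, −78 → 0 °C
Reagents that add atoms: iodine II
Why: Normant carbocupration: the alkylcopper from Grignard 6 adds syn across propyne with the alkyl group on the internal carbon, and iodinolysis of alkenylcopper 7 with retention gives the (Z)-2-methyl-1-iodoalkene (C3 cis to iodine), the geometry needed for a cis-cyclodecene.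

**Step 5**
Reactants: 8 (1Z,6R)-1-iodo-8,8-dimethoxy-2,6-dimethyloct-1-ene
Product: 9 (3R,7Z)-8-iodo-3,7-dimethyloct-7-enal
Conditions: 1 M HCl, THF, rt
Reagents that add atoms: water O
Why: Acid-catalysed acetal hydrolysis; the alkenyl iodide and the non-epimerisable C10 centre are stable.

**Step 6**
Reactants: 9 (3R,7Z)-8-iodo-3,7-dimethyloct-7-enal
Product: 10 (2S,3R,7Z)-8-iodo-3,7-dimethyl-2-[(2,2,6,6-tetramethylpiperidin-1-yl)oxy]oct-7-enal
Conditions: TEMPO (1.2 equiv), 5-benzyl-2,2,3-trimethylimidazolidin-4-one·TFA (20 mol%), CuCl2 (10 mol%), air, acetone, −10 °C; used crude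
Reagents that add atoms: TEMPO CC1(C)CCCC(C)(C)N1[O]
Why: Organocatalytic enantioselective α-oxyamination (enamine oxidation and TEMPO trapping): the catalyst shields one enamine face and sets C9 (2S), installing the future C9 ketone oxygen as a robust alkoxyamine.

**Step 7**
Reactants: 11 (4R)-4-benzyl-1,3-thiazolidine-2-thione; 12 methyl 4-chloro-4-oxobutanoate
Product: 13 methyl 4-[(4R)-4-benzyl-2-sulfanylidene-1,3-thiazolidin-3-yl]-4-oxobutanoate
Conditions: Et3N, DMAP (cat.), CH2Cl2, 0 °C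
Reagents that add atoms: none
Why: N-acylation of the thiazolidinethione auxiliary by the acid chloride gives the succinate aldol donor.

**Step 8**
Reactants: 10 (2S,3R,7Z)-8-iodo-3,7-dimethyl-2-[(2,2,6,6-tetramethylpiperidin-1-yl)oxy]oct-7-enal; 13 methyl 4-[(4R)-4-benzyl-2-sulfanylidene-1,3-thiazolidin-3-yl]-4-oxobutanoate
Product: 15 methyl (3R,4R,5S,6R,10Z)-3-{[(4R)-4-benzyl-2-sulfanylidene-1,3-thiazolidin-3-yl]carbonyl}-4-hydroxy-11-iodo-6,10-dimethyl-5-[(2,2,6,6-tetramethylpiperidin-1-yl)oxy]undec-10-enoate, via chlorotitanium enolate 14 (not isolated)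
Conditions: 13, TiCl4, i-Pr2NEt, NMP, CH2Cl2, 0 °C; then 10, −78 °C; aq. NH4Cl quench at −78 °C
Reagents that add atoms: none
Why: Crimmins titanium-mediated syn-aldol addition: the (Z)-chlorotitanium enolate 14 reacts through the non-chelated Zimmerman–Traxler chair on the face away from the benzyl group of the (R)-auxiliary, setting C7 and C8 syn with the absolute sense of the target (Felkin-matched with the 2S aminoxy aldehyde).

**Step 9**
Reactants: 15 aldol adduct (name as above)
Product: 16 methyl (3R,4R,5S,6R,10Z)-3-{[(4R)-4-benzyl-2-sulfanylidene-1,3-thiazolidin-3-yl]carbonyl}-4-[(tert-butyldimethylsilyl)oxy]-11-iodo-6,10-dimethyl-5-[(2,2,6,6-tetramethylpiperidin-1-yl)oxy]undec-10-enoate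
Conditions: TBSOTf, 2,6-lutidine, CH2Cl2, −78 °C (on crude 15)
Reagents that add atoms: tert-butyldimethylsilyl triflate CC(C)(C)[Si](C)(C)OS(=O)(=O)C(F)(F)F
Why: Immediate silylation protects O8 before it can lactonise onto the γ-ester and keeps it out of the later lactone-forming step.

**Step 10**
Reactants: 16 TBS ether (name as above)
Product: 17 methyl (3R,4R,5S,6R,10Z)-4-[(tert-butyldimethylsilyl)oxy]-3-formyl-11-iodo-6,10-dimethyl-5-[(2,2,6,6-tetramethylpiperidin-1-yl)oxy]undec-10-enoate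
Conditions: DIBAL-H (1.3 equiv), CH2Cl2, −78 °C; Rochelle salt work-up
Reagents that add atoms: none
Why: Direct DIBAL-H reduction of the N-acylthiazolidinethione (far more electrophilic than the methyl ester) stops at the aldehyde via a stable tetrahedral aluminate; the auxiliary is released and C7 is not epimerised at −78 °C.

**Step 11 (key step)**
Reactants: 17 aldehyde/alkenyl iodide/ester (name as above)
Product: 20 (4Z,6R,7S,8R,9S,10R)-8-(tert-butyldimethylsilyloxy)-9-(2,2,6,6-tetramethylpiperidin-1-yloxy)-13-norgermacr-4-en-12,6-olide, via alkenylchromium 18 (not isolated), via chromium alkoxide 19 (not isolated)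
Conditions: CrCl2 (12 equiv), NiCl2 (2 mol%), degassed DMSO/THF 3:1, 2 mM (syringe pump, 20 h), rt; then 40 °C, 3 h
Reagents that add atoms: none
Why: Proposed new method: Ni(0) oxidative addition and transmetallation turn the (Z)-alkenyl iodide into the configurationally stable alkenyl-Cr(III) 18, which adds to the C6 aldehyde in a Felkin-type macrocyclic transition state (attack anti to the C8 branch, O6 ending trans to the C7 side chain) to close the ten-membered ring, and the Cr(III) alkoxide 19 then acylates on the γ-ester to close the trans-fused lactone, so both rings form in one flask; the closest known chemistry is the Ni/Cr-mediated (Nozaki–Hiyama–Kishi) alkenyl iodide–aldehyde macrocyclisation and the spontaneous lactonisation of Cr(III) γ-alkoxy esters in Cr-mediated 2-(alkoxycarbonyl)allylations.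

**Step 12**
Reactants: 20 bicyclic lactone (name as above)
Product: 23 (4Z,6R,7S,8R,9S,10R)-8-(tert-butyldimethylsilyloxy)-9-(2,2,6,6-tetramethylpiperidin-1-yloxy)germacra-4,11(13)-dien-12,6-olide, via Mannich base 21 (not isolated), via ammonium iodide 22 (not isolated)
Conditions: LDA, THF, −78 °C; CH2=NMe2+ I−, −78 °C → rt; MeI, MeOH, rt; aq. NaHCO3/CH2Cl2
Reagents that add atoms: Eschenmoser's salt C=[N+](C)C.[I-]
Why: Eschenmoser α-methylenation: the lactone lithium enolate undergoes a Mannich reaction with the iminium salt, and quaternisation followed by E1cB loss of trimethylamine gives the exocyclic methylene; no other acidic C–H competes and C7 is untouched.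

**Step 13**
Reactants: 23 α-methylene lactone (name as above)
Product: 24 (4S,5R,6S,7S,8R,9S,10R)-8-(tert-butyldimethylsilyloxy)-4,5-dihydroxy-9-(2,2,6,6-tetramethylpiperidin-1-yloxy)germacr-11(13)-en-12,6-olide
Conditions: OsO4 (5 mol%), NMO (1.5 equiv), acetone/H2O 4:1, 0 °C
Reagents that add atoms: N-methylmorpholine N-oxide C[N+]1([O-])CCOCC1; water O; osmium tetroxide O=[Os](=O)(=O)=O (catalytic oxygen carrier)
Why: Upjohn syn-dihydroxylation: OsO4 selects the electron-rich trisubstituted ring alkene over the acrylate and adds from the peripheral face of the cis-cyclodecene (the face of O6, with H6 eclipsing the alkene and the inner face blocked by the ring), so syn addition to the (Z)-alkene gives the 4S,5R erythro diol.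

**Step 14**
Reactants: 24 diol (name as above)
Product: 25 (4S,5R,6S,7S,8R,9S,10R)-8-(tert-butyldimethylsilyloxy)-4-hydroxy-5-(2-methylpropanoyloxy)-9-(2,2,6,6-tetramethylpiperidin-1-yloxy)germacr-11(13)-en-12,6-olide
Conditions: (i-PrCO)2O (1.5 equiv), Et3N, DMAP (0.1 equiv), CH2Cl2, 0 °C
Reagents that add atoms: isobutyric anhydride CC(C)C(=O)OC(=O)C(C)C
Why: DMAP-catalysed acylation reacts only at the secondary C5–OH; the tertiary C4–OH is inert and O8/O9 are masked.

**Step 15**
Reactants: 25 isobutyrate (name as above)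
Product: 27 (4S,5R,6S,7S,8R,10R)-8-(tert-butyldimethylsilyloxy)-4-hydroxy-5-(2-methylpropanoyloxy)-9-oxogermacr-11(13)-en-12,6-olide, via alkoxyamine N-oxide 26 (not isolated)
Conditions: mCPBA (1.5 equiv), NaHCO3, CH2Cl2, 0 °C → rt
Reagents that add atoms: none
Why: Oxidative fragmentation of the alkoxyamine: mCPBA N-oxidises the hindered amine and N-oxide 26 undergoes Cope-type syn-elimination through a five-membered transition state to give the C9 ketone; the electron-poor methylene lactone is not epoxidised under buffered conditions and C8/C10 are not epimerised.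

**Step 16**
Reactants: 27 silyloxy ketone (name as above)
Product: 28 (4S,5R,6S,7R,8R,10R)-4,8-dihydroxy-5-(2-methylpropanoyloxy)-9-oxogermacr-11(13)-en-12,6-olide
Conditions: HF·pyridine, pyridine/THF, 0 °C → rt
Reagents that add atoms: none
Why: Fluoride-mediated desilylation under buffered, weakly acidic conditions leaves both esters, the lactone and the α-ketol stereocentres intact.

**Step 17**
Reactants: 28 α-hydroxy ketone (name as above); 29 angelic acid [(Z)-2-methylbut-2-enoic acid]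
Product: 31 (4S,5R,6S,7S,8R,10R)-8-[(Z)-2-methylbut-2-enoyloxy]-4-hydroxy-5-(2-methylpropanoyloxy)-9-oxogermacr-11(13)-en-12,6-olide (CNP0141258.2), via mixed anhydride 30 (not isolated)
Conditions: 29, 2,4,6-Cl3C6H2COCl, Et3N, toluene, rt, 2 h; then 28, 75 °C
Reagents that add atoms: none
Why: Yamaguchi-type esterification through mixed anhydride 30 without a nucleophilic catalyst acylates the hindered C8–OH with retention and keeps the (Z) geometry of the angelate (DMAP or acid-chloride methods cause Z to E isomerisation).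

**Compound list**
1 | (R)-citronellal [(3R)-3,7-dimethyloct-6-enal] | O=CC[C@H](C)CCC=C(C)C | starting material
2 | (6R)-8,8-dimethoxy-2,6-dimethyloct-2-ene | COC(OC)C[C@H](C)CCC=C(C)C | intermediate
3 | (4R)-6,6-dimethoxy-4-methylhexan-1-ol | COC(OC)C[C@H](C)CCCO | intermediate
4 | (3R)-6-bromo-1,1-dimethoxy-3-methylhexane | COC(OC)C[C@H](C)CCCBr | intermediate
5 | propyne | CC#C | starting material
6 | [(4R)-6,6-dimethoxy-4-methylhexyl]magnesium bromide | COC(OC)C[C@H](C)CCC[Mg]Br | intermediate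
7 | [(1Z,6R)-8,8-dimethoxy-2,6-dimethyloct-1-en-1-yl]copper | COC(OC)C[C@H](C)CCC/C(C)=C\[Cu] | intermediate
8 | (1Z,6R)-1-iodo-8,8-dimethoxy-2,6-dimethyloct-1-ene | COC(OC)C[C@H](C)CCC/C(C)=C\I | intermediate
9 | (3R,7Z)-8-iodo-3,7-dimethyloct-7-enal | O=CC[C@H](C)CCC/C(C)=C\I | intermediate
10 | (2S,3R,7Z)-8-iodo-3,7-dimethyl-2-[(2,2,6,6-tetramethylpiperidin-1-yl)oxy]oct-7-enal | O=C[C@@H](ON1C(C)(C)CCCC1(C)C)[C@H](C)CCC/C(C)=C\I | intermediate
11 | (4R)-4-benzyl-1,3-thiazolidine-2-thione | S=C1N[C@H](Cc2ccccc2)CS1 | starting material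
12 | methyl 4-chloro-4-oxobutanoate | COC(=O)CCC(=O)Cl | starting material
13 | methyl 4-[(4R)-4-benzyl-2-sulfanylidene-1,3-thiazolidin-3-yl]-4-oxobutanoate | COC(=O)CCC(=O)N1[C@H](Cc2ccccc2)CSC1=S | intermediate
14 | trichlorotitanium (Z)-enolate of 13 (O and CH2CO2Me cis) | COC(=O)C/C=C(\O[Ti](Cl)(Cl)Cl)N1[C@H](Cc2ccccc2)CSC1=S | intermediate
15 | methyl (3R,4R,5S,6R,10Z)-3-{[(4R)-4-benzyl-2-sulfanylidene-1,3-thiazolidin-3-yl]carbonyl}-4-hydroxy-11-iodo-6,10-dimethyl-5-[(2,2,6,6-tetramethylpiperidin-1-yl)oxy]undec-10-enoate | S=C1SC[C@@H](Cc2ccccc2)N1C(=O)[C@H](CC(=O)OC)[C@@H](O)[C@@H](ON3C(C)(C)CCCC3(C)C)[C@H](C)CCC/C(C)=C\I | intermediate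
16 | 4-O-TBS ether of 15 (3R,4R,5S,6R,10Z) | S=C1SC[C@@H](Cc2ccccc2)N1C(=O)[C@H](CC(=O)OC)[C@@H](O[Si](C)(C)C(C)(C)C)[C@@H](ON3C(C)(C)CCCC3(C)C)[C@H](C)CCC/C(C)=C\I | intermediate
17 | methyl (3R,4R,5S,6R,10Z)-4-[(tert-butyldimethylsilyl)oxy]-3-formyl-11-iodo-6,10-dimethyl-5-[(2,2,6,6-tetramethylpiperidin-1-yl)oxy]undec-10-enoate | O=C[C@H](CC(=O)OC)[C@@H](O[Si](C)(C)C(C)(C)C)[C@@H](ON1C(C)(C)CCCC1(C)C)[C@H](C)CCC/C(C)=C\I | intermediate
18 | (Z)-alkenylchromium(III) dichloride from 17 (C–I replaced by C–CrCl2; all stereocentres as in 17) | O=C[C@H](CC(=O)OC)[C@@H](O[Si](C)(C)C(C)(C)C)[C@@H](ON1C(C)(C)CCCC1(C)C)[C@H](C)CCC/C(C)=C\[Cr](Cl)Cl | intermediate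
19 | chromium(III) alkoxide of the ring-closed (4Z)-cyclodecenyl hydroxy ester (C6–OCrCl2; configurations as in 20) | C1/C(C)=C\[C@@H](O[Cr](Cl)Cl)[C@H](CC(=O)OC)[C@@H](O[Si](C)(C)C(C)(C)C)[C@@H](ON2C(C)(C)CCCC2(C)C)[C@H](C)CC1 | intermediate
20 | (4Z,6R,7S,8R,9S,10R)-8-(tert-butyldimethylsilyloxy)-9-(2,2,6,6-tetramethylpiperidin-1-yloxy)-13-norgermacr-4-en-12,6-olide (trans-fused γ-lactone) | C1/C(C)=C\[C@H]2OC(=O)C[C@@H]2[C@@H](O[Si](C)(C)C(C)(C)C)[C@@H](ON3C(C)(C)CCCC3(C)C)[C@H](C)CC1 | intermediate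
21 | 11-(dimethylaminomethyl) derivative of 20 (C11 epimers) | C1/C(C)=C\[C@H]2OC(=O)C(CN(C)C)[C@@H]2[C@@H](O[Si](C)(C)C(C)(C)C)[C@@H](ON3C(C)(C)CCCC3(C)C)[C@H](C)CC1 | intermediate
22 | 11-(trimethylammoniomethyl) iodide derived from 21 | C1/C(C)=C\[C@H]2OC(=O)C(C[N+](C)(C)C)[C@@H]2[C@@H](O[Si](C)(C)C(C)(C)C)[C@@H](ON3C(C)(C)CCCC3(C)C)[C@H](C)CC1.[I-] | intermediate
23 | (4Z,6R,7S,8R,9S,10R)-8-(tert-butyldimethylsilyloxy)-9-(2,2,6,6-tetramethylpiperidin-1-yloxy)germacra-4,11(13)-dien-12,6-olide | C1/C(C)=C\[C@H]2OC(=O)C(=C)[C@@H]2[C@@H](O[Si](C)(C)C(C)(C)C)[C@@H](ON3C(C)(C)CCCC3(C)C)[C@H](C)CC1 | intermediate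
24 | (4S,5R,6S,7S,8R,9S,10R)-8-(tert-butyldimethylsilyloxy)-4,5-dihydroxy-9-(2,2,6,6-tetramethylpiperidin-1-yloxy)germacr-11(13)-en-12,6-olide | C1[C@](C)(O)[C@H](O)[C@H]2OC(=O)C(=C)[C@@H]2[C@@H](O[Si](C)(C)C(C)(C)C)[C@@H](ON3C(C)(C)CCCC3(C)C)[C@H](C)CC1 | intermediate
25 | (4S,5R,6S,7S,8R,9S,10R)-8-(tert-butyldimethylsilyloxy)-4-hydroxy-5-(2-methylpropanoyloxy)-9-(2,2,6,6-tetramethylpiperidin-1-yloxy)germacr-11(13)-en-12,6-olide | C1[C@](C)(O)[C@H](OC(=O)C(C)C)[C@H]2OC(=O)C(=C)[C@@H]2[C@@H](O[Si](C)(C)C(C)(C)C)[C@@H](ON3C(C)(C)CCCC3(C)C)[C@H](C)CC1 | intermediate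
26 | piperidine N-oxide of 25 | C1[C@](C)(O)[C@H](OC(=O)C(C)C)[C@H]2OC(=O)C(=C)[C@@H]2[C@@H](O[Si](C)(C)C(C)(C)C)[C@@H](O[N+]3([O-])C(C)(C)CCCC3(C)C)[C@H](C)CC1 | intermediate
27 | (4S,5R,6S,7S,8R,10R)-8-(tert-butyldimethylsilyloxy)-4-hydroxy-5-(2-methylpropanoyloxy)-9-oxogermacr-11(13)-en-12,6-olide | C1[C@](C)(O)[C@H](OC(=O)C(C)C)[C@H]2OC(=O)C(=C)[C@@H]2[C@@H](O[Si](C)(C)C(C)(C)C)C(=O)[C@H](C)CC1 | intermediate
28 | (4S,5R,6S,7R,8R,10R)-4,8-dihydroxy-5-(2-methylpropanoyloxy)-9-oxogermacr-11(13)-en-12,6-olide | C1[C@](C)(O)[C@H](OC(=O)C(C)C)[C@H]2OC(=O)C(=C)[C@@H]2[C@@H](O)C(=O)[C@H](C)CC1 | intermediate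
29 | angelic acid [(Z)-2-methylbut-2-enoic acid] | C/C=C(/C)C(=O)O | starting material
30 | (Z)-2-methylbut-2-enoic 2,4,6-trichlorobenzoic anhydride | C/C=C(/C)C(=O)OC(=O)c1c(Cl)cc(Cl)cc1Cl | intermediate
31 | (4S,5R,6S,7S,8R,10R)-8-[(Z)-2-methylbut-2-enoyloxy]-4-hydroxy-5-(2-methylpropanoyloxy)-9-oxogermacr-11(13)-en-12,6-olide (CNP0141258.2) | C=C1C(=O)O[C@H]2[C@H]1[C@@H](OC(=O)/C(C)=C\C)C(=O)[C@H](C)CCC[C@](C)(O)[C@@H]2OC(=O)C(C)C | target

**Step count**
Total: 17 steps. Longest linear sequence: 16 steps (1–6 and 8–17, from 1); step 7 is a one-step side branch.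

**Three steps most likely to fail**

Step 11 (Ni/Cr ring closure with lactonisation). Felkin control and the 1,3-influence of the C8 silyloxy group are not reinforcing, so the C6 epimer may dominate. In that case the route sets out from 17 as before and accepts the cis-fused 6-epi lactone F1. This is saponified (LiOH, THF/H2O, then mild acidification) to the 6-epi hydroxy acid F2. F2 is then re-lactonised under Mitsunobu conditions (PPh3, DIAD, toluene, 5 mM): the carboxylate displaces the activated allylic C6–OH with inversion. This comes back to the route at 20, with C6 set by SN2 inversion instead of by the addition step.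

Step 13 (face of the dihydroxylation). If osmium adds from the other face of the cyclodecene, the fallback sets out from 23 with a Woodward-type cis-hydroxylation using I2 and silver isobutyrate in benzene containing one equivalent of water. The iodonium ion forms on the face osmium prefers, and isobutyrate opens it at the tertiary C4 to give the trans iodo isobutyrate F3. Its ester carbonyl then displaces iodide at C5 with inversion, and hydrolysis with acyl shift to the secondary oxygen places both oxygens on the opposite face. This comes back to the route directly at 25 and makes step 14 unnecessary.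

Step 15 (mCPBA fragmentation of a hindered alkoxyamine in a dense setting). If N-oxidation is too slow or unselective, the fallback sets out from 25 with reductive N–O cleavage (Zn dust, AcOH/THF/H2O, 50 °C) to the C9 alcohol F4. Dess–Martin periodinane (NaHCO3, CH2Cl2) then oxidises it, coming back to the route at 27.

**Further compounds**
F1 | step 11 | 6-epi lactone: (4Z,6S,7S,8R,9S,10R)-8-(tert-butyldimethylsilyloxy)-9-(2,2,6,6-tetramethylpiperidin-1-yloxy)-13-norgermacr-4-en-12,6-olide (cis-fused) | C1/C(C)=C\[C@@H]2OC(=O)C[C@@H]2[C@@H](O[Si](C)(C)C(C)(C)C)[C@@H](ON3C(C)(C)CCCC3(C)C)[C@H](C)CC1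
F2 | step 11 | 6-epi hydroxy acid: ring-opened 6-hydroxy-12-oic acid of F1 | C1/C(C)=C\[C@H](O)[C@H](CC(=O)O)[C@@H](O[Si](C)(C)C(C)(C)C)[C@@H](ON2C(C)(C)CCCC2(C)C)[C@H](C)CC1
F3 | step 13 | trans iodo isobutyrate: 5-iodo-4-(2-methylpropanoyloxy) adduct of 23 (C4 as in 25, C5 inverted) | C1[C@](C)(OC(=O)C(C)C)[C@@H](I)[C@H]2OC(=O)C(=C)[C@@H]2[C@@H](O[Si](C)(C)C(C)(C)C)[C@@H](ON3C(C)(C)CCCC3(C)C)[C@H](C)CC1
F4 | step 15 | C9 alcohol: (9S)-9-hydroxy analogue of 25 | C1[C@](C)(O)[C@H](OC(=O)C(C)C)[C@H]2OC(=O)C(=C)[C@@H]2[C@@H](O[Si](C)(C)C(C)(C)C)[C@@H](O)[C@H](C)CC1
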